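**Strategy.** The target's dihydrofuran ring (O1, C2, C3, C3a, C7a) carries an aryl group on C2 and, on C3, one exocyclic carbon next to the arene carbon C3a. This pattern maps onto a (2S)-flavanone, in which that carbon is the ring carbonyl C4. Oxidation with PhI(OAc)2 in trimethyl orthoformate shifts the arene carbon from C4 to C3, so that the six-membered pyranone ring contracts to the five-membered ring, C4 is expelled as a methyl ester and the 2,3-trans relationship is set, all in one operation. The precursor is a 2-aryl-6-alkyl-8-methoxychroman-4-one, made by enantioselective addition of an arylboronic acid to a chromone catalysed by Pd(OCOCF3)2 and a chiral pyridine-oxazoline ligand.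

Key step: step 5

Remark 1: (R)-t-BuPyOx, (R)-4-tert-butyl-2-(pyridin-2-yl)-4,5-dihydrooxazole, is assumed to deliver the (2S)-flavanone by analogy with the facial sense this ligand class shows on cyclic enones; if the opposite sense is found, the (S)-ligand is used.

Remark 2: The target is drawn as the free hydrogen sulfate, so it is released from its sodium salt in the last operation; the salt is the form suited to storage.

**Step 1**
Reactants: 1 1-(2-hydroxy-3-methoxyphenyl)ethan-1-one
Product: 2 1-(5-bromo-2-hydroxy-3-methoxyphenyl)ethan-1-one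
Conditions: NBS, MeCN, 0 °C to rt
Reagents that add atoms: N-bromosuccinimide, O=C1CCC(=O)N1Br
Why: Electrophilic aromatic bromination, in which the phenol directs para to a position that is also meta to the acetyl group, so only C5 should react.

**Step 2**
Reactants: 2 1-(5-bromo-2-hydroxy-3-methoxyphenyl)ethan-1-one
Product: 4 6-bromo-8-methoxy-4H-chromen-4-one, via enaminone 3 (not isolated)
Conditions: Me2NCH(OMe)2, toluene, 100 °C; then conc. HCl, CH2Cl2, 40 °C
Reagents that add atoms: N,N-dimethylformamide dimethyl acetal, COC(OC)N(C)C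
Why: Enaminone chromone synthesis, in which condensation of the methyl ketone with the amide acetal is followed by acid-promoted addition of the phenol to the enaminone and loss of dimethylamine.

**Step 3**
Reactants: 4 6-bromo-8-methoxy-4H-chromen-4-one; 5 (allyloxy)(tert-butyl)diphenylsilane
Product: 7 6-[3-(tert-butyldiphenylsilyloxy)propyl]-8-methoxy-4H-chromen-4-one, via alkyl-9-BBN borane 6 (not isolated)
Conditions: 5, 9-BBN, THF, 0 °C to rt; then 4, PdCl2(dppf) (cat.), K3PO4, DMF/H2O, 50 °C
Reagents that add atoms: none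
Why: Anti-Markovnikov hydroboration of the terminal alkene followed by B-alkyl Suzuki-Miyaura coupling with the aryl bromide, a reliable sp3-sp2 coupling that should leave the chromone enone untouched under the mild phosphate base.

**Step 4**
Reactants: 7 6-[3-(tert-butyldiphenylsilyloxy)propyl]-8-methoxy-4H-chromen-4-one; 8 [4-(benzyloxy)-3-methoxyphenyl]boronic acid
Product: 9 (2S)-2-[4-(benzyloxy)-3-methoxyphenyl]-6-[3-(tert-butyldiphenylsilyloxy)propyl]-8-methoxychroman-4-one
Conditions: Pd(OCOCF3)2 (cat.), (R)-t-BuPyOx (cat.), NH4PF6, H2O, ClCH2CH2Cl, 60 °C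
Reagents that add atoms: none
Why: Enantioselective conjugate addition of an arylboronic acid to a chromone by a cationic divalent palladium pyridine-oxazoline catalyst, in which aryl-palladium insertion across C2=C3 sets C2 on the face left open by the tert-butyl group of the ligand and protonolysis of the palladium enolate releases the flavanone without base, so retro-oxa-Michael racemisation is avoided.

**Step 5**
Reactants: 9 (2S)-2-[4-(benzyloxy)-3-methoxyphenyl]-6-[3-(tert-butyldiphenylsilyloxy)propyl]-8-methoxychroman-4-one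
Product: 12 methyl (2S,3S)-2-[4-(benzyloxy)-3-methoxyphenyl]-5-[3-(tert-butyldiphenylsilyloxy)propyl]-7-methoxy-2,3-dihydrobenzofuran-3-carboxylate, via methyl enol ether 10 (not isolated), via iodane ketal 11 (not isolated)
Conditions: PhI(OAc)2, H2SO4 (cat.), HC(OMe)3, rt; aq. NaHCO3 work-up
Reagents that add atoms: trimethyl orthoformate, COC(OC)OC
Why: Acid and orthoformate convert the ketone into methyl enol ether 10, which the trivalent iodine electrophile attacks at C3 on the face opposite the C2 aryl group, and methanol capture at C4 gives iodane ketal 11 with an equatorial C3-I bond antiperiplanar to C4-C4a. Departure of iodobenzene triggers a 1,2-shift of the ring A carbon C4a from C4 to C3 with inversion at C3, leaving a dimethoxycarbenium ion at the extruded C4 that collapses to the methyl ester. The closest known reaction type is the oxidative ring contraction of flavanones to methyl trans-2-aryl-2,3-dihydrobenzofuran-3-carboxylates with Tl(NO3)3 or PhI(OAc)2 in trimethyl orthoformate, a semipinacol-type 1,2-aryl shift. The five-membered ring O1-C2-C3-C3a-C7a is closed by this ring contraction through a bridged, phenonium-like transition state (the C3-C3a bond forms as the C4-C4a bond breaks), not by cyclisation of an open chain. C2 is untouched and keeps the S configuration from step 4, while the new centre C3 is controlled by anti attack of iodine and inversion during the shift, which places the ester trans to the aryl group, also the thermodynamically preferred arrangement. The step needs migration of C4a in preference to the electron-rich C2 aryl group (the isoflavone pathway) and to dehydrogenation to the flavone; the diequatorial arrangement of aryl and iodine in 11 aligns only the C4-C4a bond with the leaving group, and the ring oxygen ortho to C4a stabilises the bridged transition state.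

**Step 6**
Reactants: 12 methyl (2S,3S)-2-[4-(benzyloxy)-3-methoxyphenyl]-5-[3-(tert-butyldiphenylsilyloxy)propyl]-7-methoxy-2,3-dihydrobenzofuran-3-carboxylate
Product: 13 methyl (2S,3S)-2-[4-(benzyloxy)-3-methoxyphenyl]-5-(3-hydroxypropyl)-7-methoxy-2,3-dihydrobenzofuran-3-carboxylate
Conditions: HF·pyridine, THF/pyridine, 0 °C to rt
Reagents that add atoms: none
Why: Fluoride-mediated desilylation of the primary silyl ether in a buffered, non-basic medium that should avoid epimerisation at C3 and retro-oxa-Michael opening of the β-aryloxy ester.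

**Step 7**
Reactants: 13 methyl (2S,3S)-2-[4-(benzyloxy)-3-methoxyphenyl]-5-(3-hydroxypropyl)-7-methoxy-2,3-dihydrobenzofuran-3-carboxylate
Product: 14 sodium 3-[(2S,3S)-2-[4-(benzyloxy)-3-methoxyphenyl]-7-methoxy-3-(methoxycarbonyl)-2,3-dihydrobenzofuran-5-yl]propyl sulfate
Conditions: SO3·pyridine, pyridine, rt; then aq. NaHCO3
Reagents that add atoms: sulfur trioxide-pyridine complex, O=S(=O)([O-])[n+]1ccccc1; sodium hydrogen carbonate, [Na+].OC([O-])=O
Why: O-Sulfation of the only free hydroxyl group with the sulfur trioxide-pyridine complex, selective because the phenol is a benzyl ether and the C3 carbon is still at the ester oxidation level.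

**Step 8**
Reactants: 14 sodium 3-[(2S,3S)-2-[4-(benzyloxy)-3-methoxyphenyl]-7-methoxy-3-(methoxycarbonyl)-2,3-dihydrobenzofuran-5-yl]propyl sulfate
Product: 15 sodium 3-[(2S,3R)-2-[4-(benzyloxy)-3-methoxyphenyl]-3-(hydroxymethyl)-7-methoxy-2,3-dihydrobenzofuran-5-yl]propyl sulfate
Conditions: LiBH4, THF, MeOH (2 equiv), 0 °C to rt; aq. NaCl work-up
Reagents that add atoms: none
Why: Chemoselective hydride reduction of the methyl ester with LiBH4, which should leave the alkyl sulfate monoanion (not an electrophile towards borohydride) and both stereocentres untouched; the C3 descriptor changes from S to R only because the substituent priorities change.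

**Step 9**
Reactants: 15 sodium 3-[(2S,3R)-2-[4-(benzyloxy)-3-methoxyphenyl]-3-(hydroxymethyl)-7-methoxy-2,3-dihydrobenzofuran-5-yl]propyl sulfate
Product: 16 3-[(2S,3R)-2-(4-hydroxy-3-methoxyphenyl)-3-(hydroxymethyl)-7-methoxy-2,3-dihydrobenzofuran-5-yl]propyl hydrogen sulfate
Conditions: H2 (1 atm), 10% Pd/C, MeOH, rt; then HCl (1.0 equiv), H2O, 0 °C, C18 desalting, lyophilisation
Reagents that add atoms: none
Why: Hydrogenolysis of the aryl benzyl ether over Pd/C, which should be faster than cleavage of the cyclic benzylic C2-O1 bond, followed by protonation of the sulfate salt with one equivalent of acid in the cold.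

**Compound list**

1 | 1-(2-hydroxy-3-methoxyphenyl)ethan-1-one | CC(=O)c1cccc(OC)c1O | starting material
2 | 1-(5-bromo-2-hydroxy-3-methoxyphenyl)ethan-1-one | CC(=O)c1cc(Br)cc(OC)c1O | intermediate
3 | (E)-1-(5-bromo-2-hydroxy-3-methoxyphenyl)-3-(dimethylamino)prop-2-en-1-one | CN(C)/C=C/C(=O)c1cc(Br)cc(OC)c1O | intermediate (not isolated)
4 | 6-bromo-8-methoxy-4H-chromen-4-one | O=c1ccoc2c1cc(Br)cc2OC | intermediate
5 | (allyloxy)(tert-butyl)diphenylsilane | C=CCO[Si](c1ccccc1)(c1ccccc1)C(C)(C)C | starting material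
6 | 9-[3-(tert-butyldiphenylsilyloxy)propyl]-9-borabicyclo[3.3.1]nonane | CC(C)(C)[Si](OCCCB1C2CCCC1CCC2)(c1ccccc1)c1ccccc1 | intermediate (not isolated)
7 | 6-[3-(tert-butyldiphenylsilyloxy)propyl]-8-methoxy-4H-chromen-4-one | O=c1ccoc2c1cc(CCCO[Si](c3ccccc3)(c3ccccc3)C(C)(C)C)cc2OC | intermediate
8 | [4-(benzyloxy)-3-methoxyphenyl]boronic acid | COc1cc(B(O)O)ccc1OCc1ccccc1 | starting material
9 | (2S)-2-[4-(benzyloxy)-3-methoxyphenyl]-6-[3-(tert-butyldiphenylsilyloxy)propyl]-8-methoxychroman-4-one | O=C1C[C@@H](c2ccc(OCc3ccccc3)c(OC)c2)Oc2c1cc(CCCO[Si](c3ccccc3)(c3ccccc3)C(C)(C)C)cc2OC | intermediate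
10 | (2S)-2-[4-(benzyloxy)-3-methoxyphenyl]-6-[3-(tert-butyldiphenylsilyloxy)propyl]-4,8-dimethoxy-2H-chromene | COC1=C[C@@H](c2ccc(OCc3ccccc3)c(OC)c2)Oc2c1cc(CCCO[Si](c3ccccc3)(c3ccccc3)C(C)(C)C)cc2OC | intermediate (not isolated)
11 | (2R,3R)-3-[acetoxy(phenyl)-λ3-iodanyl]-2-[4-(benzyloxy)-3-methoxyphenyl]-6-[3-(tert-butyldiphenylsilyloxy)propyl]-4,4,8-trimethoxychromane (aryl and iodine trans) | COC1(OC)[C@H]([I](OC(C)=O)c2ccccc2)[C@@H](c2ccc(OCc3ccccc3)c(OC)c2)Oc2c1cc(CCCO[Si](c3ccccc3)(c3ccccc3)C(C)(C)C)cc2OC | intermediate (not isolated)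
12 | methyl (2S,3S)-2-[4-(benzyloxy)-3-methoxyphenyl]-5-[3-(tert-butyldiphenylsilyloxy)propyl]-7-methoxy-2,3-dihydrobenzofuran-3-carboxylate (2,3-trans) | COc1cc([C@H]2Oc3c(OC)cc(CCCO[Si](c4ccccc4)(c4ccccc4)C(C)(C)C)cc3[C@@H]2C(=O)OC)ccc1OCc1ccccc1 | intermediate
13 | methyl (2S,3S)-2-[4-(benzyloxy)-3-methoxyphenyl]-5-(3-hydroxypropyl)-7-methoxy-2,3-dihydrobenzofuran-3-carboxylate | COc1cc([C@H]2Oc3c(OC)cc(CCCO)cc3[C@@H]2C(=O)OC)ccc1OCc1ccccc1 | intermediate
14 | sodium 3-[(2S,3S)-2-[4-(benzyloxy)-3-methoxyphenyl]-7-methoxy-3-(methoxycarbonyl)-2,3-dihydrobenzofuran-5-yl]propyl sulfate | COc1cc([C@H]2Oc3c(OC)cc(CCCOS(=O)(=O)[O-])cc3[C@@H]2C(=O)OC)ccc1OCc1ccccc1.[Na+] | intermediate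
15 | sodium 3-[(2S,3R)-2-[4-(benzyloxy)-3-methoxyphenyl]-3-(hydroxymethyl)-7-methoxy-2,3-dihydrobenzofuran-5-yl]propyl sulfate | COc1cc([C@H]2Oc3c(OC)cc(CCCOS(=O)(=O)[O-])cc3[C@@H]2CO)ccc1OCc1ccccc1.[Na+] | intermediate
16 | 3-[(2S,3R)-2-(4-hydroxy-3-methoxyphenyl)-3-(hydroxymethyl)-7-methoxy-2,3-dihydrobenzofuran-5-yl]propyl hydrogen sulfate | COc1cc([C@H]2Oc3c(OC)cc(CCCOS(=O)(=O)O)cc3[C@@H]2CO)ccc1O | target

**Step count and risks**

Total step count: 9. Longest linear sequence: 9 steps (1 to 16); compounds 5 and 8 are purchased and enter in one step each.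

Steps most likely to fail:

1. Step 5 (key step). The electron-rich C2 aryl group may migrate in place of C4a (isoflavone formation), the enol ether may simply be dehydrogenated to the flavone, the acidic medium may remove the silyl ether, and reversible opening of the pyranone ring may erode the C2 configuration.
 Fallback: set out from 9 and contract the ring by a Wolff rearrangement instead. Trifluoroacetylation of the lithium enolate (LiN(SiMe3)2, CF3CO2CH2CF3, THF, -78 °C) would give (2S)-2-[4-(benzyloxy)-3-methoxyphenyl]-6-[3-(tert-butyldiphenylsilyloxy)propyl]-8-methoxy-3-(trifluoroacetyl)chroman-4-one F1. Detrifluoroacetylative diazo transfer (MsN3, Et3N, H2O, MeCN) would give the 3-diazo ketone (2R)-2-[4-(benzyloxy)-3-methoxyphenyl]-6-[3-(tert-butyldiphenylsilyloxy)propyl]-3-diazo-8-methoxychroman-4-one F2, in which the descriptor changes but the spatial arrangement at C2 does not. Irradiation (300 nm or longer) in MeOH should shift C4a from C4 to the carbene carbon C3, and methanol traps the ketene as 12 mixed with its C3 epimer, the cis ester methyl (2S,3R)-2-[4-(benzyloxy)-3-methoxyphenyl]-5-[3-(tert-butyldiphenylsilyloxy)propyl]-7-methoxy-2,3-dihydrobenzofuran-3-carboxylate F3. Equilibration with NaOMe in MeOH at 0 °C converts F3 into the trans ester, and the route is rejoined at 12.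

2. Step 4. The electron-rich, hindered chromone may insert slowly, the boronic acid may protodeboronate, and the facial selectivity may be insufficient or of the wrong sense.
 Fallback: set out from 7 and separate instead of induce. Addition of 8 with Pd(OCOCF3)2 and 2,2'-bipyridine would give the racemic flavanone rac-2-[4-(benzyloxy)-3-methoxyphenyl]-6-[3-(tert-butyldiphenylsilyloxy)propyl]-8-methoxychroman-4-one F4. Kinetic resolution by asymmetric transfer hydrogenation (HCO2H/Et3N, with the enantiomer of RuCl(p-cymene)(TsDPEN) that reduces the (2R)-ketone faster) would convert the unwanted enantiomer into the cis alcohol (2R,4R)-2-[4-(benzyloxy)-3-methoxyphenyl]-6-[3-(tert-butyldiphenylsilyloxy)propyl]-8-methoxychroman-4-ol F5. The unreacted (2S)-ketone is separated by chromatography, and the route is rejoined at 9.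

3. Step 8. The sulfate salt may dissolve poorly, the reduction may stall, basic borohydride species may trigger β-elimination that opens the dihydrofuran ring, and some sulfate may be lost on work-up.
 Fallback: set out from 12 and reduce before sulfation. LiBH4 in THF would give the alcohol [(2S,3R)-2-[4-(benzyloxy)-3-methoxyphenyl]-5-[3-(tert-butyldiphenylsilyloxy)propyl]-7-methoxy-2,3-dihydrobenzofuran-3-yl]methanol F6. Acetylation (Ac2O, pyridine) would give [(2S,3R)-2-[4-(benzyloxy)-3-methoxyphenyl]-5-[3-(tert-butyldiphenylsilyloxy)propyl]-7-methoxy-2,3-dihydrobenzofuran-3-yl]methyl acetate F7. Desilylation (HF·pyridine) would give [(2S,3R)-2-[4-(benzyloxy)-3-methoxyphenyl]-5-(3-hydroxypropyl)-7-methoxy-2,3-dihydrobenzofuran-3-yl]methyl acetate F8. Sulfation (SO3·pyridine, then NaHCO3) would give sodium 3-[(2S,3R)-3-(acetoxymethyl)-2-[4-(benzyloxy)-3-methoxyphenyl]-7-methoxy-2,3-dihydrobenzofuran-5-yl]propyl sulfate F9. Methanolysis of the acetate (K2CO3, MeOH), harmless once no ester sits on C3, rejoins the route at 15.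

**Further compounds**

F1 | step 5 | (2S)-2-[4-(benzyloxy)-3-methoxyphenyl]-6-[3-(tert-butyldiphenylsilyloxy)propyl]-8-methoxy-3-(trifluoroacetyl)chroman-4-one (C3 epimers and enol form) | O=C1C(C(=O)C(F)(F)F)[C@@H](c2ccc(OCc3ccccc3)c(OC)c2)Oc2c1cc(CCCO[Si](c3ccccc3)(c3ccccc3)C(C)(C)C)cc2OC
F2 | step 5 | (2R)-2-[4-(benzyloxy)-3-methoxyphenyl]-6-[3-(tert-butyldiphenylsilyloxy)propyl]-3-diazo-8-methoxychroman-4-one | O=C1C(=[N+]=[N-])[C@@H](c2ccc(OCc3ccccc3)c(OC)c2)Oc2c1cc(CCCO[Si](c3ccccc3)(c3ccccc3)C(C)(C)C)cc2OC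
F3 | step 5 | methyl (2S,3R)-2-[4-(benzyloxy)-3-methoxyphenyl]-5-[3-(tert-butyldiphenylsilyloxy)propyl]-7-methoxy-2,3-dihydrobenzofuran-3-carboxylate (2,3-cis) | COc1cc([C@H]2Oc3c(OC)cc(CCCO[Si](c4ccccc4)(c4ccccc4)C(C)(C)C)cc3[C@H]2C(=O)OC)ccc1OCc1ccccc1
F4 | step 4 | rac-2-[4-(benzyloxy)-3-methoxyphenyl]-6-[3-(tert-butyldiphenylsilyloxy)propyl]-8-methoxychroman-4-one | O=C1CC(c2ccc(OCc3ccccc3)c(OC)c2)Oc2c1cc(CCCO[Si](c3ccccc3)(c3ccccc3)C(C)(C)C)cc2OC
F5 | step 4 | (2R,4R)-2-[4-(benzyloxy)-3-methoxyphenyl]-6-[3-(tert-butyldiphenylsilyloxy)propyl]-8-methoxychroman-4-ol (2,4-cis) | O[C@@H]1C[C@H](c2ccc(OCc3ccccc3)c(OC)c2)Oc2c1cc(CCCO[Si](c3ccccc3)(c3ccccc3)C(C)(C)C)cc2OC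
F6 | step 8 | [(2S,3R)-2-[4-(benzyloxy)-3-methoxyphenyl]-5-[3-(tert-butyldiphenylsilyloxy)propyl]-7-methoxy-2,3-dihydrobenzofuran-3-yl]methanol | COc1cc([C@H]2Oc3c(OC)cc(CCCO[Si](c4ccccc4)(c4ccccc4)C(C)(C)C)cc3[C@@H]2CO)ccc1OCc1ccccc1
F7 | step 8 | [(2S,3R)-2-[4-(benzyloxy)-3-methoxyphenyl]-5-[3-(tert-butyldiphenylsilyloxy)propyl]-7-methoxy-2,3-dihydrobenzofuran-3-yl]methyl acetate | COc1cc([C@H]2Oc3c(OC)cc(CCCO[Si](c4ccccc4)(c4ccccc4)C(C)(C)C)cc3[C@@H]2COC(C)=O)ccc1OCc1ccccc1
F8 | step 8 | [(2S,3R)-2-[4-(benzyloxy)-3-methoxyphenyl]-5-(3-hydroxypropyl)-7-methoxy-2,3-dihydrobenzofuran-3-yl]methyl acetate | COc1cc([C@H]2Oc3c(OC)cc(CCCO)cc3[C@@H]2COC(C)=O)ccc1OCc1ccccc1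
F9 | step 8 | sodium 3-[(2S,3R)-3-(acetoxymethyl)-2-[4-(benzyloxy)-3-methoxyphenyl]-7-methoxy-2,3-dihydrobenzofuran-5-yl]propyl sulfate | COc1cc([C@H]2Oc3c(OC)cc(CCCOS(=O)(=O)[O-])cc3[C@@H]2COC(C)=O)ccc1OCc1ccccc1.[Na+]
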